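(The readings are calculated from invented constants, and the scatter is random.)

Amounts first: the grey flask starts with c(coupling partner) at 40.0 mM against c(starting material) at 300 mM. The coupling partner is therefore the limiting reagent there, and target can reach at most 13.3% of the starting material charged. What matters is how much of that partner ends as target. In the violet run, 37.8% of the partner charged stands as target at 56 min; that share of the charge is the capture.

| flask | starting material | coupling partner | time |
|---|---|---|---|
| violet | 100 mM | 120 mM |  |
| teal | 100 mM | 360 mM |  |
| grey | 300 mM | 40.0 mM | 56 min |

| run | time / min | [target] / mM |
|---|---|---|
| violet run | 7.0 | 17.1 |
| violet run | 14 | 29.3 |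
| violet run | 21 | 35.8 |
| violet run | 28 | 41.4 |
| violet run | 35 | 41.3 |
| violet run | 42 | 43.0 |
| violet run | 49 | 45.3 |
| violet run | 56 | 45.3 |
| teal run | 7.0 | 23.4 |
| teal run | 14 | 38.2 |
| teal run | 21 | 45.6 |
| teal run | 28 | 52.9 |
| teal run | 35 | 55.9 |
| teal run | 42 | 58.3 |
| teal run | 49 | 58.6 |
| teal run | 56 | 59.4 |

(scatter of a reading: 1 mM)

- how the opening rate goes with [coupling partner] round the charge of the violet run: the exponent of the rate at two percent of starting material gone to target
- target in the grey run at 56 min, as a share of the starting material charged

The partner charge is the first setting. By hand, a rate first order in the partner grows 3.00-fold from the violet run to the teal run. At the first reading the teal run holds 1.37 times the target of the violet run, a rough mean exponent of 0.286 across that span. The reckoning here takes this mean as its estimate of the order round the violet charge. Target at the last reading rises from 45.3 mM to 59.4 mM, but capture drops to 16.5% in the teal run.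

Time is the second setting. By hand, target should keep rising with time, yet the violet run reads 45.3 mM at 49 min and 45.3 mM at 56 min. The last reading of the violet run is therefore taken as its plateau, within the scatter.

The starting material charge is the third setting, and neither run moves it. By hand, more starting material per partner should raise capture. The odds of capture are 0.606 in the violet run and 0.198 in the teal run. Divided by the ratio of starting material to partner charged, they give 0.728 and 0.711. Carrying the violet value to the grey run gives odds of 5.46, a capture of 84.5%, and so 11.3% of the starting material charged.

The forecast gives 0.4 for the order and 9.5% for the grey run, a share below the reckoning here, and notes that “The order in starting material is untested”.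

The flask gives an order of 0.48 and 9.36% in the grey run.

    starting material + coupling partner → target (3.174 L mol⁻¹ min⁻¹)
    starting material + coupling partner → side product (0.5178 L mol⁻¹ min⁻¹)
    starting material + coupling partner ⇌ idle substrate-reagent adduct, settled at all times (80.00 L mol⁻¹)
    coupling partner → lost reagent (0.1500 min⁻¹)

Capture in the grey run is thus 70.2%, higher than the 37.8% of the violet run but lower than the 84.5% reckoned. At the violet charge, starting material and coupling partner sit parked as idle substrate-reagent adduct, and with that parking taken away the exponent in coupling partner goes from 0.48 to 1.0.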